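**Plan**

1. Cuts (cembrane locants: C1 bears the isopropyl group, C1=C2–C3=C4 is the diene, C7 bears the acetate, the oxolane is O–C8–C9–C10–C11, C12 is the tertiary carbinol, C13 and C14 lead back to C1): the C7 acetate; C1=C2 (ketone–enal McMurry coupling, opens the 14-membered ring); C13–C14 (azaenolate plus terminal oxirane, detaches a C5 ketone arm); what remains is the C15 chain of (E,E)-farnesyl acetate.
2. The oxolane is not closed directly: its O–C11 bond is traced back to the O–C12 bond of an oxane (O, C8, C9, C10, C11, C12) that carries bromine on C11, and this oxane comes from two oxiranes (C7–C8 and C11–C12) on the farnesyl chain.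
3. Forward order: C13 hydroxylation, C11–C12 oxirane, C7–C8 oxirane, directed bromide opening at C11, 6-exo closure to the oxane, ring contraction to the oxolane, C12–C13 oxirane, ketone arm, enal, 14-membered carbocycle, acetate.
4. Enabling feature: in the oxane the ring oxygen is bonded to the fully substituted C12, and its O–C12 bond lies antiperiplanar to the equatorial C11–Br bond; loss of bromide is therefore assisted by oxygen, the oxiranium ion is opened at C12, and the 1,3-diaxial contact between the C8 and C12 substituents is relieved.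
5. Stereochemistry: C11/C12 come from the Sharpless oxirane (C11 inverted twice, by bromide and then by the ring oxygen; C12 inverted once, by water); C7/C8 come from the Shi oxirane (C8 inverted once in the 6-exo closure, C7 retained); C3=C4 comes from farnesyl acetate and C1=C2 from the McMurry step. The helpers (C13 hydroxyl as directing group and later oxirane handle, bromine as leaving group) are gone after step 7.

Key step: step 6

Remark: commercial farnesyl acetate is taken as the (2E,6E) isomer; locants in the text are cembrane locants, while systematic names of open-chain compounds keep chain locants (chain 1, 2, 3, 6, 7, 10, 11, 12 = C2, C3, C4, C7, C8, C11, C12, C13).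

**Step 1**
Reactants: 1 (2E,6E)-3,7,11-trimethyldodeca-2,6,10-trien-1-yl acetate [(E,E)-farnesyl acetate]
Product: 2 (2E,6E,10E)-12-hydroxy-3,7,11-trimethyldodeca-2,6,10-trien-1-yl acetate
Conditions: SeO2 (cat.), t-BuOOH, salicylic acid (cat.), CH2Cl2, rt
Reagents that add atoms: tert-butyl hydroperoxide CC(C)(C)OO (terminal oxidant); SeO2 O=[Se]=O (catalytic oxygen carrier)
Why: Catalytic SeO2 allylic oxidation (ene reaction, then [2,3]-sigmatropic shift) should hydroxylate the (E)-methyl group of the most electron-rich, terminal trisubstituted alkene and spare the alkene deactivated by the allylic acetate; no stereocentre is formed and the C11=C12 geometry is kept.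

**Step 2**
Reactants: 2 (2E,6E,10E)-12-hydroxy-3,7,11-trimethyldodeca-2,6,10-trien-1-yl acetate
Product: 3 (2E,6E,10R,11R)-10,11-epoxy-12-hydroxy-3,7,11-trimethyldodeca-2,6-dien-1-yl acetate
Conditions: Ti(OiPr)4 (cat.), D-(−)-diethyl tartrate (cat.), t-BuOOH, 4 Å molecular sieves, CH2Cl2, −20 °C
Reagents that add atoms: tert-butyl hydroperoxide CC(C)(C)OO
Why: Sharpless asymmetric epoxidation acts only on the allylic-alcohol alkene, and with D-(−)-diethyl tartrate the (E)-2-methylalk-2-en-1-ol should give the (R,R)-oxirane at C11/C12 under reagent control.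

**Step 3**
Reactants: 3 (2E,6E,10R,11R)-10,11-epoxy-12-hydroxy-3,7,11-trimethyldodeca-2,6-dien-1-yl acetate
Product: 4 (2E,6R,7R,10R,11R)-6,7:10,11-diepoxy-12-hydroxy-3,7,11-trimethyldodec-2-en-1-yl acetate
Conditions: 1,2:4,5-di-O-isopropylidene-β-D-erythro-2,3-hexodiulo-2,6-pyranose (Shi ketone, cat.), KHSO5 (as the triple salt 2KHSO5·KHSO4·K2SO4), K2CO3, Bu4NHSO4 (cat.), MeCN/CH2(OMe)2/aq. Na2B4O7 buffer, 0 °C
Reagents that add atoms: KHSO5 [K+].[O-]S(=O)(=O)OO
Why: Shi epoxidation (chiral dioxirane from the D-fructose-derived ketone) should oxidise the isolated, electron-rich C7=C8 alkene from the face that gives the (7R,8R)-oxirane, while the C3=C4 alkene is protected by the electron-withdrawing allylic acetate.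

**Step 4**
Reactants: 4 (2E,6R,7R,10R,11R)-6,7:10,11-diepoxy-12-hydroxy-3,7,11-trimethyldodec-2-en-1-yl acetate
Product: 5 (2E,6R,7R,10S,11R)-10-bromo-6,7-epoxy-11,12-dihydroxy-3,7,11-trimethyldodec-2-en-1-yl acetate
Conditions: Ti(OiPr)4, Et2NH·HBr, CH2Cl2, 0 °C → rt; aq. tartaric acid work-up
Reagents that add atoms: diethylammonium bromide CC[NH2+]CC.[Br-]
Why: Titanium-mediated, hydroxyl-directed opening of a 2,3-epoxy alcohol: only the oxirane chelated through the C13 hydroxyl is activated, and bromide attacks the secondary C11 in an SN2 step (C12 is quaternary and stays in the titanium diolate chelate), so C11 is inverted to (S), C12 keeps its oxygen and the C7–C8 oxirane is left.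

**Step 5**
Reactants: 5 (2E,6R,7R,10S,11R)-10-bromo-6,7-epoxy-11,12-dihydroxy-3,7,11-trimethyldodec-2-en-1-yl acetate
Product: 6 (2E,6R)-6-[(2S,5S,6R)-5-bromo-6-(hydroxymethyl)-2,6-dimethyloxan-2-yl]-6-hydroxy-3-methylhex-2-en-1-yl acetate
Conditions: (+)-camphor-10-sulfonic acid (cat.), CH2Cl2, 0 °C → rt
Reagents that add atoms: none
Why: Acid-catalysed intramolecular epoxide opening by the tertiary C12 hydroxyl, 6-exo-tet and at the tertiary C8 (Markovnikov), should close the oxane with inversion at C8 to (S) and retention at C7, the C11 position being blocked as bromide and the C13 hydroxyl reaching C8 only through a seven-membered ring.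

**Step 6**
Reactants: 6 (2E,6R)-6-[(2S,5S,6R)-5-bromo-6-(hydroxymethyl)-2,6-dimethyloxan-2-yl]-6-hydroxy-3-methylhex-2-en-1-yl acetate
Product: 8 (2E,6R)-6-[(2S,5R)-5-[(2S)-1,2-dihydroxypropan-2-yl]-2-methyloxolan-2-yl]-6-hydroxy-3-methylhex-2-en-1-yl acetate, via oxiranium triflate 7 (not isolated)
Conditions: AgOTf, 2,6-lutidine, THF/H2O (3:1), rt, dark
Reagents that add atoms: water O
Why: Silver ion removes bromide from C11 while the ring oxygen, whose O–C12 bond is antiperiplanar to the equatorial C11–Br bond, attacks C11 from the rear to give the bicyclic oxiranium ion 7, and water then opens 7 at C12, so the oxane (O, C8, C9, C10, C11, C12) becomes the oxolane (O, C8, C9, C10, C11) and C12 leaves the ring as the tertiary carbinol. The closest known reaction type is the anchimerically assisted solvolytic ring contraction of 3-halo- and 3-sulfonyloxy-oxanes to 2-(1-hydroxyalkyl)oxolanes through epoxonium ions. The only ring closed is the transient three-membered oxiranium (3-exo-tet attack of the ether oxygen on C11); the five-membered ring is what is left when the O–C12 bond breaks. Both stereocentres arise stereospecifically by SN2 inversion: C11 goes from (S) to (R) under control of the bromide configuration set in step 4, and C12 goes from (R) to (S) under control of the oxane oxygen. The step needs water to open 7 at C12 and not at C11 or C8: C12 is fully substituted and lies only in the strained three-membered ring, attack at C11 would merely give back a six-membered ring, and attack at C8 would break an unstrained bond. Relief of the 1,3-diaxial contact between the C8 and C12 substituents of the 2,2,6,6-tetrasubstituted oxane should add driving force, and the buffer keeps the new tertiary carbinol and the allylic acetate from acid.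

**Step 7**
Reactants: 8 (2E,6R)-6-[(2S,5R)-5-[(2S)-1,2-dihydroxypropan-2-yl]-2-methyloxolan-2-yl]-6-hydroxy-3-methylhex-2-en-1-yl acetate
Product: 10 (2E,6R)-3-methyl-6-[(2S,5R)-2-methyl-5-[(2S)-2-methyloxiran-2-yl]oxolan-2-yl]hex-2-ene-1,6-diol, via primary tosylate 9 (not isolated)
Conditions: TsCl, Et3N, Bu2SnO (cat.), CH2Cl2, 0 °C; then K2CO3, MeOH, rt
Reagents that add atoms: none
Why: Tin-catalysed regioselective tosylation of the primary hydroxyl of the C12/C13 diol, then Williamson-type 3-exo-tet closure by the tertiary alkoxide, should give the 2,2-disubstituted oxirane without touching the C12–O bond (configuration kept), and the methanolic carbonate removes the allylic acetate in the same flask.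

**Step 8**
Reactants: 11 3-methylbutan-2-one; 12 1,1-dimethylhydrazine
Product: 13 3-methylbutan-2-one N,N-dimethylhydrazone
Conditions: AcOH (cat.), EtOH, reflux; distillation
Reagents that add atoms: none
Why: Acid-catalysed condensation of a ketone with 1,1-dimethylhydrazine gives the N,N-dimethylhydrazone; no stereocentre is involved.

**Step 9**
Reactants: 10 (2E,6R)-3-methyl-6-[(2S,5R)-2-methyl-5-[(2S)-2-methyloxiran-2-yl]oxolan-2-yl]hex-2-ene-1,6-diol; 13 3-methylbutan-2-one N,N-dimethylhydrazone
Product: 15 (2E,6R)-6-[(2S,5R)-5-[(2S)-2-hydroxy-6-methyl-5-oxoheptan-2-yl]-2-methyloxolan-2-yl]-3-methylhex-2-ene-1,6-diol, via hydroxy hydrazone 14 (not isolated)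
Conditions: 13, LiN(iPr)2 (excess), THF, −78 → 0 °C; then 10, 0 °C → rt; H2O; then AcOH/NaOAc buffer (pH 4.5), THF/H2O, rt
Reagents that add atoms: water O
Why: Hydrazone alkylation with an epoxide: the azaenolate formed at the methyl group of 13 opens the oxirane at its unhindered CH2 (C13) in an SN2 step, so C12 keeps its configuration, excess base covers the two hydroxyls, and buffered hydrolysis of the C=N bond releases the isopropyl ketone.

**Step 10**
Reactants: 15 (2E,6R)-6-[(2S,5R)-5-[(2S)-2-hydroxy-6-methyl-5-oxoheptan-2-yl]-2-methyloxolan-2-yl]-3-methylhex-2-ene-1,6-diol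
Product: 16 (2E,6R)-6-hydroxy-6-[(2S,5R)-5-[(2S)-2-hydroxy-6-methyl-5-oxoheptan-2-yl]-2-methyloxolan-2-yl]-3-methylhex-2-enal
Conditions: MnO2, CH2Cl2, rt
Reagents that add atoms: none
Why: MnO2 oxidation is selective for the allylic primary alcohol and should give the (E)-enal while the secondary and tertiary hydroxyls stay.

**Step 11**
Reactants: 16 (2E,6R)-6-hydroxy-6-[(2S,5R)-5-[(2S)-2-hydroxy-6-methyl-5-oxoheptan-2-yl]-2-methyloxolan-2-yl]-3-methylhex-2-enal
Product: 17 (1E,3E,7R,8S,11R,12S)-8,11-epoxycembra-1,3-diene-7,12-diol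
Conditions: TiCl3(DME)1.5, Zn–Cu couple, DME, reflux, slow addition of 16 (high dilution)
Reagents that add atoms: none
Why: Intramolecular McMurry coupling joins the ketone carbon C1 and the aldehyde carbon C2 on low-valent titanium and deoxygenates to the C1=C2 bond, closing the 14-membered ring; ethers and saturated alcohols are tolerated, and the isomer with the isopropyl group trans to C3 (the target geometry) should be favoured because the smaller CH2 group, not the isopropyl group, then sits in the crowded position cis to C3.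

**Step 12**
Reactants: 17 (1E,3E,7R,8S,11R,12S)-8,11-epoxycembra-1,3-diene-7,12-diol
Product: 18 (1E,3E,7R,8S,11R,12S)-8,11-epoxy-12-hydroxycembra-1,3-dien-7-yl acetate (CNP0199953.2)
Conditions: Ac2O, pyridine, 4-(dimethylamino)pyridine (cat.), CH2Cl2, 0 °C → rt
Reagents that add atoms: acetic anhydride CC(=O)OC(C)=O
Why: Nucleophile-catalysed acylation should acetylate the secondary C7 hydroxyl and leave the hindered tertiary C12 hydroxyl, with no change at any stereocentre.

**Compound list**

1 | (2E,6E)-3,7,11-trimethyldodeca-2,6,10-trien-1-yl acetate [(E,E)-farnesyl acetate] | CC(=O)OC/C=C(\C)CC/C=C(\C)CCC=C(C)C | starting material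
2 | (2E,6E,10E)-12-hydroxy-3,7,11-trimethyldodeca-2,6,10-trien-1-yl acetate | CC(=O)OC/C=C(\C)CC/C=C(\C)CC/C=C(\C)CO | intermediate
3 | (2E,6E,10R,11R)-10,11-epoxy-12-hydroxy-3,7,11-trimethyldodeca-2,6-dien-1-yl acetate | CC(=O)OC/C=C(\C)CC/C=C(\C)CC[C@H]1O[C@]1(C)CO | intermediate
4 | (2E,6R,7R,10R,11R)-6,7:10,11-diepoxy-12-hydroxy-3,7,11-trimethyldodec-2-en-1-yl acetate | CC(=O)OC/C=C(\C)CC[C@H]1O[C@]1(C)CC[C@H]1O[C@]1(C)CO | intermediate
5 | (2E,6R,7R,10S,11R)-10-bromo-6,7-epoxy-11,12-dihydroxy-3,7,11-trimethyldodec-2-en-1-yl acetate | CC(=O)OC/C=C(\C)CC[C@H]1O[C@]1(C)CC[C@H](Br)[C@](C)(O)CO | intermediate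
6 | (2E,6R)-6-[(2S,5S,6R)-5-bromo-6-(hydroxymethyl)-2,6-dimethyloxan-2-yl]-6-hydroxy-3-methylhex-2-en-1-yl acetate | CC(=O)OC/C=C(\C)CC[C@@H](O)[C@]1(C)CC[C@H](Br)[C@@](C)(CO)O1 | intermediate
7 | bicyclic oxiranium ion (oxygen bonded to C8, C11 and C12; 1-oxoniabicyclo[3.1.0]hexane core), triflate salt, formed in the flask and not isolated | CC(=O)OC/C=C(\C)CC[C@@H](O)[C@]1(C)CC[C@H]2[O+]1[C@]2(C)CO.[O-]S(=O)(=O)C(F)(F)F | intermediate
8 | (2E,6R)-6-[(2S,5R)-5-[(2S)-1,2-dihydroxypropan-2-yl]-2-methyloxolan-2-yl]-6-hydroxy-3-methylhex-2-en-1-yl acetate | CC(=O)OC/C=C(\C)CC[C@@H](O)[C@]1(C)CC[C@@H](O1)[C@@](C)(O)CO | intermediate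
9 | (2E,6R)-6-hydroxy-6-[(2S,5R)-5-[(2S)-2-hydroxy-1-(tosyloxy)propan-2-yl]-2-methyloxolan-2-yl]-3-methylhex-2-en-1-yl acetate, formed in the flask and not isolated | CC(=O)OC/C=C(\C)CC[C@@H](O)[C@]1(C)CC[C@@H](O1)[C@@](C)(O)COS(=O)(=O)c1ccc(C)cc1 | intermediate
10 | (2E,6R)-3-methyl-6-[(2S,5R)-2-methyl-5-[(2S)-2-methyloxiran-2-yl]oxolan-2-yl]hex-2-ene-1,6-diol | OC/C=C(\C)CC[C@@H](O)[C@]1(C)CC[C@@H](O1)[C@]2(C)CO2 | intermediate
11 | 3-methylbutan-2-one | CC(=O)C(C)C | starting material
12 | 1,1-dimethylhydrazine | CN(C)N | starting material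
13 | 3-methylbutan-2-one N,N-dimethylhydrazone | CC(C)C(C)=NN(C)C | intermediate
14 | (2E,6R)-6-[(2S,5R)-5-[(2S)-5-(2,2-dimethylhydrazinylidene)-2-hydroxy-6-methylheptan-2-yl]-2-methyloxolan-2-yl]-3-methylhex-2-ene-1,6-diol, formed in the flask and not isolated | OC/C=C(\C)CC[C@@H](O)[C@]1(C)CC[C@@H](O1)[C@@](C)(O)CCC(=NN(C)C)C(C)C | intermediate
15 | (2E,6R)-6-[(2S,5R)-5-[(2S)-2-hydroxy-6-methyl-5-oxoheptan-2-yl]-2-methyloxolan-2-yl]-3-methylhex-2-ene-1,6-diol | OC/C=C(\C)CC[C@@H](O)[C@]1(C)CC[C@@H](O1)[C@@](C)(O)CCC(=O)C(C)C | intermediate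
16 | (2E,6R)-6-hydroxy-6-[(2S,5R)-5-[(2S)-2-hydroxy-6-methyl-5-oxoheptan-2-yl]-2-methyloxolan-2-yl]-3-methylhex-2-enal | O=C/C=C(\C)CC[C@@H](O)[C@]1(C)CC[C@@H](O1)[C@@](C)(O)CCC(=O)C(C)C | intermediate
17 | (1E,3E,7R,8S,11R,12S)-8,11-epoxycembra-1,3-diene-7,12-diol | O[C@@H]1CC/C(C)=C/C=C(/C(C)C)CC[C@](C)(O)[C@H]2CC[C@]1(C)O2 | intermediate
18 | (1E,3E,7R,8S,11R,12S)-8,11-epoxy-12-hydroxycembra-1,3-dien-7-yl acetate (CNP0199953.2) | CC(=O)O[C@@H]1CC/C(C)=C/C=C(/C(C)C)CC[C@](C)(O)[C@H]2CC[C@]1(C)O2 | target

**Count and risks**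

Total step count: 12. Longest linear sequence: 11 steps (steps 1 to 7 and 9 to 12, from 1 to 18).

Steps most likely to fail:

Step 11. The ketone–enal coupling may give poor control of the geometry of the new C1=C2 bond, may stall at the pinacol stage, or may couple between molecules instead of closing the ring. The fallback is stepwise and stereospecific and sets out from 16. TiCl3(DME)1.5/Zn–Cu in DME at 0 to 25 °C should stop at the pinacol stage and give the macrocyclic 1,2-diol (3E,7R,8S,11R,12S)-8,11-epoxycembr-3-ene-1,2,7,12-tetraol F1 as separable diastereomers. 1,1'-Thiocarbonyldiimidazole (toluene, 80 °C) then converts the diastereomer that has C3 and C14 cis on the new five-membered ring into the cyclic 1,2-thionocarbonate F2. Corey–Winter olefination (1,3-dimethyl-2-phenyl-1,3,2-diazaphospholidine, 40 °C) removes it by syn elimination and gives 17, where the route is rejoined.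

Step 6. Water may open the oxiranium ion at C11, which only returns a six-membered ring; the neighbouring C13 hydroxyl may compete with water for C12; or HBr may be lost by elimination. The fallback builds the oxolane directly by epoxide opening and sets out from 4. K2CO3 in MeOH removes the acetate to give the bis-epoxy diol (2E,6R,7R,10R,11R)-6,7:10,11-diepoxy-3,7,11-trimethyldodec-2-ene-1,12-diol F3. KOt-Bu in t-BuOH/THF (0 °C → rt) then triggers the Payne rearrangement of the 2,3-epoxy alcohol (the C13 alkoxide attacks C12 with inversion). The C11 alkoxide released in this way closes the oxolane by 5-exo-tet attack on C8 with inversion. This is the same stereochemical outcome as steps 4 to 7 and gives 10, where the route is rejoined.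

Step 4. Chemoselection between the two oxiranes may be lost, bromide may attack the tertiary C12, or the diethylamine set free may open the oxirane. The fallback opens the oxirane before the second one exists and sets out from 3. Li2NiBr4 in THF (an undirected, strictly SN2 bromide source) opens the single oxirane of 3 at the secondary C11 to give the bromo diol (2E,6E,10S,11R)-10-bromo-11,12-dihydroxy-3,7,11-trimethyldodeca-2,6-dien-1-yl acetate F4. The C7=C8 alkene is then epoxidised with the same ketone, used in larger amount under its near-neutral protocol (KHSO5, NaHCO3, aqueous MeCN, pH 7 to 8, 0 °C), so that the bromohydrin is not closed back to an oxirane. This gives 5, where the route is rejoined.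

**Further compounds**

F1 | step 11 | (3E,7R,8S,11R,12S)-8,11-epoxycembr-3-ene-1,2,7,12-tetraol (configuration at C1 and C2 not fixed) | O[C@@H]1CC/C(C)=C/C(O)C(O)(C(C)C)CC[C@](C)(O)[C@H]2CC[C@]1(C)O2
F2 | step 11 | cyclic 1,2-thionocarbonate of F1 | O[C@@H]1CC/C(C)=C/C3OC(=S)OC3(C(C)C)CC[C@](C)(O)[C@H]2CC[C@]1(C)O2
F3 | step 6 | (2E,6R,7R,10R,11R)-6,7:10,11-diepoxy-3,7,11-trimethyldodec-2-ene-1,12-diol | OC/C=C(\C)CC[C@H]1O[C@]1(C)CC[C@H]1O[C@]1(C)CO
F4 | step 4 | (2E,6E,10S,11R)-10-bromo-11,12-dihydroxy-3,7,11-trimethyldodeca-2,6-dien-1-yl acetate | CC(=O)OC/C=C(\C)CC/C=C(\C)CC[C@H](Br)[C@](C)(O)CO
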